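**Plan**

- Retrosynthesis: the two phenolic O–H bonds are masked as benzyl ethers. The C2–C3 single bond of the O–C1–C2–C3–aryl linker is traced back to a C2=C3 alkene, which is cut by cross-metathesis into a vinylarene and an allyl ester. The vinyl C=C goes back to an aryl aldehyde, and the ester C(acyl)–O bond to allyl alcohol and stearoyl chloride.
- Enabling feature: C3 is a benzylic carbon on the benzene ring, and C2–C1–O is a two-carbon unit that can arrive as the terminal alkene of an already acylated allyl alcohol. An aryl–CH=CH2 / CH2=CH–CH2–O–acyl pair therefore maps exactly onto the linker.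
- Forward: no ring is formed. 5-Hydroxyvanillin 1 is dibenzylated to 2 and methylenated to 3; allyl alcohol 4 and stearoyl chloride 5 give allyl stearate 6; 3 and 6 are joined to the cinnamyl ester 7; the alkene is saturated to 8 and the benzyl groups are removed to give the target 9.
- Stereochemistry: the target has no stereocentre. The E alkene of 7 is the only stereo-element on the way and disappears in step 5.

Key step: step 4

Remark: the linker carbons are numbered C1 (bearing the ester oxygen), C2 and C3 (benzylic); 5-hydroxyvanillin, allyl alcohol and stearoyl chloride are taken as purchasable.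

**Route**

Step 1
Reactants: 1 5-hydroxyvanillin (3,4-dihydroxy-5-methoxybenzaldehyde)
Product: 2 3,4-bis(benzyloxy)-5-methoxybenzaldehyde
Conditions: BnBr (2.4 equiv), K2CO3 (3 equiv), DMF, 60 °C, N2
Reagents that add atoms: benzyl bromide, BrCc1ccccc1
Why: Williamson ether synthesis, in which K2CO3 generates both phenoxides of the catechol and each displaces bromide from the benzylic halide by SN2, the non-enolizable aldehyde and the methyl ether being inert to the base.

Step 2
Reactants: 2 3,4-bis(benzyloxy)-5-methoxybenzaldehyde
Product: 3 1,2-bis(benzyloxy)-3-methoxy-5-vinylbenzene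
Conditions: Ph3PCH3Br, KOtBu, THF, 0 °C to rt
Reagents that add atoms: methyltriphenylphosphonium bromide, C[P+](c1ccccc1)(c1ccccc1)c1ccccc1.[Br-]
Why: Wittig methylenation, in which the non-stabilized ylide adds to the non-enolizable aryl aldehyde and the adduct collapses to the terminal alkene, driven by P=O bond formation, without touching the benzyl or methyl ethers.

Step 3
Reactants: 4 allyl alcohol (prop-2-en-1-ol); 5 stearoyl chloride (octadecanoyl chloride)
Product: 6 allyl stearate (prop-2-en-1-yl octadecanoate)
Conditions: Et3N, DMAP (cat.), CH2Cl2, 0 °C to rt
Reagents that add atoms: none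
Why: Nucleophilic acyl substitution (DMAP-catalysed O-acylation of a primary alcohol by an acid chloride) with Et3N as acid scavenger, a slight excess of the volatile alcohol being removed on evaporation.

Step 4
Reactants: 3 1,2-bis(benzyloxy)-3-methoxy-5-vinylbenzene; 6 allyl stearate
Product: 7 (E)-3-[3,4-bis(benzyloxy)-5-methoxyphenyl]allyl stearate
Conditions: RuCl2(SIMes)(=CH-C6H4-2-OiPr) (second-generation Hoveyda–Grubbs catalyst, SIMes = 1,3-bis(2,4,6-trimethylphenyl)imidazolidin-2-ylidene, 5 mol%), 1,4-benzoquinone (10 mol%), 6 (3 equiv), CH2Cl2, 40 °C, slow addition of 3, Ar sparge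
Reagents that add atoms: none
Why: Olefin cross-metathesis: the ruthenium alkylidene released from RuCl2(SIMes)(=CH-C6H4-2-OiPr) adds to each terminal alkene by [2+2] cycloaddition, the ruthenacyclobutanes open by cycloreversion, and exchange of the alkylidene halves joins benzylic C3 to C2 while ethylene is purged from the solution. The closest known reaction type is the cross-metathesis of styrenes with allyl acetate and other primary allylic esters under N-heterocyclic-carbene ruthenium catalysts, which gives (E)-cinnamyl esters. No ring is closed and no stereocentre is created; the E geometry follows from reversible secondary metathesis under thermodynamic control and is of no consequence because step 5 removes the double bond. The selectivity required is cross-coupling over self-coupling of either partner: both alkenes are unhindered, monosubstituted and fast-reacting with this catalyst (the vinyl group of 3 has no ortho substituent, the alkene of 6 no allylic branching), so the distribution is essentially statistical and is steered by a threefold excess of the cheap ester 6, whose self-metathesis is reversible, and by slow addition of 3, which keeps its stationary concentration low and disfavours the slow, practically irreversible stilbene formation. 1,4-Benzoquinone is added to suppress ruthenium-hydride-mediated migration of the allyl double bond towards the ester oxygen.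

Step 5
Reactants: 7 (E)-3-[3,4-bis(benzyloxy)-5-methoxyphenyl]allyl stearate
Product: 8 3-[3,4-bis(benzyloxy)-5-methoxyphenyl]propyl stearate
Conditions: H2 (1 atm), RhCl(PPh3)3 (10 mol%), PhMe/EtOH (1:1), rt to 40 °C
Reagents that add atoms: none
Why: Homogeneous hydrogenation with RhCl(PPh3)3, which delivers H2 to the unhindered 1,2-disubstituted alkene but does not cleave benzylic or allylic C–O bonds, so the benzyl ethers and the stearate should stay in place, something heterogeneous palladium would not guarantee for a cinnamyl ester.

Step 6
Reactants: 8 3-[3,4-bis(benzyloxy)-5-methoxyphenyl]propyl stearate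
Product: 9 3-(3,4-dihydroxy-5-methoxyphenyl)propyl stearate (target)
Conditions: H2 (1 atm), 10% Pd/C, EtOAc/EtOH, rt; filtration and concentration under Ar
Reagents that add atoms: none
Why: Catalytic hydrogenolysis of the two aryl benzyl ethers on palladium, which should release the catechol cleanly because the alkene is already saturated (no allylic C–O bond remains) and the alkyl ester and the aryl methyl ether are inert to H2 on Pd/C.

**Compound list**

1 | 5-hydroxyvanillin (3,4-dihydroxy-5-methoxybenzaldehyde) | COc1cc(C=O)cc(O)c1O | starting material
2 | 3,4-bis(benzyloxy)-5-methoxybenzaldehyde | COc1cc(C=O)cc(OCc2ccccc2)c1OCc1ccccc1 | intermediate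
3 | 1,2-bis(benzyloxy)-3-methoxy-5-vinylbenzene | C=Cc1cc(OC)c(OCc2ccccc2)c(OCc2ccccc2)c1 | intermediate
4 | allyl alcohol (prop-2-en-1-ol) | C=CCO | starting material
5 | stearoyl chloride (octadecanoyl chloride) | CCCCCCCCCCCCCCCCCC(Cl)=O | starting material
6 | allyl stearate (prop-2-en-1-yl octadecanoate) | CCCCCCCCCCCCCCCCCC(=O)OCC=C | intermediate
7 | (E)-3-[3,4-bis(benzyloxy)-5-methoxyphenyl]allyl stearate | CCCCCCCCCCCCCCCCCC(=O)OC/C=C/c1cc(OC)c(OCc2ccccc2)c(OCc2ccccc2)c1 | intermediate
8 | 3-[3,4-bis(benzyloxy)-5-methoxyphenyl]propyl stearate | CCCCCCCCCCCCCCCCCC(=O)OCCCc1cc(OC)c(OCc2ccccc2)c(OCc2ccccc2)c1 | intermediate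
9 | 3-(3,4-dihydroxy-5-methoxyphenyl)propyl stearate | CCCCCCCCCCCCCCCCCC(=O)OCCCc1cc(O)c(O)c(OC)c1 | target

**Count**

Total steps: 6. Longest linear sequence: 5 steps (steps 1, 2, 4, 5 and 6, from 5-hydroxyvanillin 1).

**Steps most likely to fail**

Step 4. The partner selection is close to statistical, so self-metathesis of the vinylarene, ruthenium-hydride-induced double-bond migration in the allyl ester, and a tedious chromatographic separation from surplus lipophilic ester may erode the outcome. The fallback makes the C2=C3 alkene by carbonyl olefination and sets out from aldehyde 2. Horner–Wadsworth–Emmons reaction with triethyl phosphonoacetate and NaH in THF (0 °C to rt) should give ethyl (E)-3-[3,4-bis(benzyloxy)-5-methoxyphenyl]prop-2-enoate F1. Reduction with i-Bu2AlH in CH2Cl2 at −78 °C should give (E)-3-[3,4-bis(benzyloxy)-5-methoxyphenyl]prop-2-en-1-ol F2. Acylation of F2 with stearoyl chloride 5 (Et3N, DMAP, CH2Cl2) comes back to the route at 7.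

Step 5. Turnover of the rhodium catalyst at the conjugated, 1,2-disubstituted alkene may be slow, and prolonged exposure may bring allylic C–O cleavage or alkene migration towards the ester oxygen. The fallback saturates the chain before the fatty ester is in place, so that no allylic C–O bond is present during reduction; it sets out from aldehyde 2. Wittig reaction with methyl (triphenylphosphoranylidene)acetate in toluene at 80 °C should give methyl (E)-3-[3,4-bis(benzyloxy)-5-methoxyphenyl]prop-2-enoate F3; the methyl ester is chosen to match the methanol of the next operation. Conjugate reduction with NaBH4 and catalytic NiCl2·6H2O in MeOH/THF at 0 °C should give methyl 3-[3,4-bis(benzyloxy)-5-methoxyphenyl]propanoate F4. LiAlH4 in THF at 0 °C should give 3-[3,4-bis(benzyloxy)-5-methoxyphenyl]propan-1-ol F5. Acylation of F5 with stearoyl chloride 5 (Et3N, DMAP, CH2Cl2) comes back to the route at 8.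

Step 6. Hydrogenolysis may stall through poor solubility of the waxy substrate or poisoning of the palladium surface by residual phosphine, and the liberated electron-rich catechol may oxidize in air during filtration. The fallback abandons hydrogenolysis for a Lewis-acid dealkylation. It sets out from 8 and treats it with BCl3 and pentamethylbenzene (a non-basic benzyl-cation scavenger) in CH2Cl2 at −78 °C, followed by a methanol quench and degassed work-up. At this temperature the aryl methyl ether and the alkyl ester should survive, and the fallback arrives directly at 9. It makes no new compound (entry F0).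

**Further compounds**

F1 | step 4 | ethyl (E)-3-[3,4-bis(benzyloxy)-5-methoxyphenyl]prop-2-enoate | CCOC(=O)/C=C/c1cc(OC)c(OCc2ccccc2)c(OCc2ccccc2)c1
F2 | step 4 | (E)-3-[3,4-bis(benzyloxy)-5-methoxyphenyl]prop-2-en-1-ol | OC/C=C/c1cc(OC)c(OCc2ccccc2)c(OCc2ccccc2)c1
F3 | step 5 | methyl (E)-3-[3,4-bis(benzyloxy)-5-methoxyphenyl]prop-2-enoate | COC(=O)/C=C/c1cc(OC)c(OCc2ccccc2)c(OCc2ccccc2)c1
F4 | step 5 | methyl 3-[3,4-bis(benzyloxy)-5-methoxyphenyl]propanoate | COC(=O)CCc1cc(OC)c(OCc2ccccc2)c(OCc2ccccc2)c1
F5 | step 5 | 3-[3,4-bis(benzyloxy)-5-methoxyphenyl]propan-1-ol | OCCCc1cc(OC)c(OCc2ccccc2)c(OCc2ccccc2)c1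
F0 | step 6 | none | none
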